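The 1,3,4-trisubstituted benzene ring is assembled rather than bought. Ring carbons C3 and C4, which carry the allylic C1′ methylene and the methoxy oxygen on neighbouring positions, are the two sp carbons of a 1-methoxyalkyne; C1, C2, C5 and C6 come from methyl coumalate, whose ester carbon sits para to OMe and is later grown into the Z-propenoic acid. One thermal cycloaddition with loss of CO2 forms both new ring bonds and fixes this substitution pattern. The precursor is a (4E,6R)-1-methoxydeca-4,8-dien-1-yne carrying a TBS-protected carbinol, reached by Wittig olefination, asymmetric allylboration, prenyl-forming cross-metathesis and acetylide alkylation.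

Key step: step 8

Remark: the allylborane of step 2 is specified by its pinene series and by the isopinocampheol it releases, because the sign attached to this reagent is not used uniformly.
Remark: the two bridgehead carbons of adduct 14 form on both faces and are written without configuration, since both diastereomers collapse to the same arene.

Step 1
Reactants: 1 (tert-butyldimethylsilyloxy)acetaldehyde; 2 2-(triphenylphosphoranylidene)propanal
Product: 3 (2E)-4-[(tert-butyldimethylsilyl)oxy]-2-methylbut-2-enal
Conditions: toluene, 80 °C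
Reagents that add atoms: none
Why: Wittig olefination with a stabilised formyl ylide, which attacks the unhindered aliphatic aldehyde 1 faster than the conjugated product and should give the (E)-trisubstituted enal that becomes the C2′=C3′ alkene of the side chain.

Step 2
Reactants: 3 (2E)-4-[(tert-butyldimethylsilyl)oxy]-2-methylbut-2-enal
Product: 5 (4R,5E)-7-[(tert-butyldimethylsilyl)oxy]-5-methylhepta-1,5-dien-4-ol, via diisopinocampheylborinate ester 4 (not isolated)
Conditions: B-allyldiisopinocampheylborane of the (−)-α-pinene series, Et2O, −78 °C; then NaOH, H2O2, H2O, 0 °C to rt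
Reagents that add atoms: B-allyldiisopinocampheylborane ((−)-α-pinene series), C=CCB([C@H]1C[C@H]2C[C@@H]([C@@H]1C)C2(C)C)[C@H]1C[C@H]2C[C@@H]([C@@H]1C)C2(C)C
Why: Brown allylboration through a chair six-membered transition state, in which the isopinocampheyl groups of this series deliver allyl to the re face of the enal carbonyl in a 1,2-addition and so set the carbinol carbon as R under reagent control, the oxidative work-up then cleaving the borinate.

Step 3
Reactants: 5 (4R,5E)-7-[(tert-butyldimethylsilyl)oxy]-5-methylhepta-1,5-dien-4-ol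
Product: 6 (4R,5E)-4,7-bis[(tert-butyldimethylsilyl)oxy]-5-methylhepta-1,5-diene
Conditions: TBSCl, imidazole, DMF, rt
Reagents that add atoms: tert-butyldimethylsilyl chloride, CC(C)(C)[Si](C)(C)Cl
Why: Imidazole-promoted silylation of a secondary allylic alcohol, which masks the hydroxyl for the organolithium, thermal and hydride steps and does not touch the stereocentre.

Step 4
Reactants: 6 (4R,5E)-4,7-bis[(tert-butyldimethylsilyl)oxy]-5-methylhepta-1,5-diene
Product: 7 (2E,4R)-1,4-bis[(tert-butyldimethylsilyl)oxy]-3,7-dimethylocta-2,6-diene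
Conditions: 2-methylbut-2-ene (large excess), second-generation Grubbs catalyst RuCl2(=CHPh)(PCy3)(H2IMes) (5 mol %), CH2Cl2, 40 °C, sealed vessel
Reagents that add atoms: 2-methylbut-2-ene, CC=C(C)C
Why: Olefin cross-metathesis of the monosubstituted alkene with excess 2-methylbut-2-ene should give the prenyl terminus with loss of propene, while the trisubstituted, allylically oxygenated alkene is too hindered to enter the catalytic cycle.

Step 5
Reactants: 7 (2E,4R)-1,4-bis[(tert-butyldimethylsilyl)oxy]-3,7-dimethylocta-2,6-diene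
Product: 8 (2E,4R)-4-[(tert-butyldimethylsilyl)oxy]-3,7-dimethylocta-2,6-dien-1-ol
Conditions: HF·pyridine, pyridine, THF, 0 °C
Reagents that add atoms: none
Why: Chemoselective fluoride-mediated silyl ether cleavage, in which the unhindered primary allylic TBS ether should react much faster with buffered HF·pyridine than the secondary one flanked by the branched alkene.

Step 6
Reactants: 8 (2E,4R)-4-[(tert-butyldimethylsilyl)oxy]-3,7-dimethylocta-2,6-dien-1-ol
Product: 9 {[(2E,4R)-1-bromo-3,7-dimethylocta-2,6-dien-4-yl]oxy}(tert-butyl)dimethylsilane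
Conditions: CBr4, PPh3, CH2Cl2, 0 °C; used at once
Reagents that add atoms: carbon tetrabromide, BrC(Br)(Br)Br
Why: Appel reaction, in which bromide displaces the alkoxyphosphonium group by SN2 at the primary allylic carbon at 0 °C, which should give the linear E-bromide without transposition under neutral conditions that spare the silyl ether.

Step 7
Reactants: 9 {[(2E,4R)-1-bromo-3,7-dimethylocta-2,6-dien-4-yl]oxy}(tert-butyl)dimethylsilane; 10 2-chloro-1,1-dimethoxyethane
Product: 12 tert-butyl{[(4E,6R)-1-methoxy-5,9-dimethyldeca-4,8-dien-1-yn-6-yl]oxy}dimethylsilane, via lithium methoxyacetylide 11 (not isolated)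
Conditions: 10 (1.3 equiv), LiNEt2 (3.0 equiv per 10, from n-BuLi and Et2NH), THF, 0 °C; then 9, DMPU, −78 to −20 °C; NH4Cl quench; Et3N-deactivated silica
Reagents that add atoms: none
Why: Twofold base-induced elimination and deprotonation of 10 gives the alkoxyacetylide, whose SN2 alkylation at the primary allylic bromide in THF/DMPU at low temperature should outrun attack at the hindered γ-carbon and N-alkylation by the liberated amine, and the slight excess of 10 leaves no free amide to deprotonate the doubly activated CH2 of 12.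

Step 8
Reactants: 12 tert-butyl{[(4E,6R)-1-methoxy-5,9-dimethyldeca-4,8-dien-1-yn-6-yl]oxy}dimethylsilane; 13 methyl coumalate
Product: 15 methyl 3-[(2E,4R)-4-{[tert-butyl(dimethyl)silyl]oxy}-3,7-dimethylocta-2,6-dien-1-yl]-4-methoxybenzoate, via bicyclic lactone adduct 14 (not isolated)
Conditions: 13 (2 equiv), toluene, 110 °C, sealed tube, argon
Reagents that add atoms: none
Why: The electron-poor 2-pyrone diene of 13 and the electron-rich ynol ether 12 combine in an inverse-electron-demand Diels–Alder reaction in which the nucleophilic, chain-bearing alkyne carbon bonds to pyrone C6 (the vinylogous acceptor terminus, also β to the ester) and the methoxy-bearing carbon bonds to C3, and the 2-oxabicyclo[2.2.2]octadienone 14 then expels CO2 by retro-[4+2] to give the arene. The closest known reaction type is the cycloaddition–decarboxylation of 2-pyrone-5-carboxylates with heteroatom-substituted alkynes, enol ethers and ketene acetals, which gives para-substituted benzoates. The benzene ring is closed by an intermolecular [4+2] cycloaddition that forms the arene bonds C2–C3 and C4–C5, not by cyclisation of a tether, and loss of CO2 makes the closure irreversible. No stereocentre is created in 15: the two bridgehead centres of 14 are transient and the silyloxy-bearing C4′ is a spectator. The only selectivity needed is regiochemical, and it is secured by the matched polarisation of the two partners, which places OMe para and the side chain meta to the ester; the isolated trisubstituted alkenes are too electron-neutral to compete as dienophiles, and a methyl ynol ether has no β-hydrogen for retro-ene loss to a ketene at this temperature.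

Step 9
Reactants: 15 methyl 3-[(2E,4R)-4-{[tert-butyl(dimethyl)silyl]oxy}-3,7-dimethylocta-2,6-dien-1-yl]-4-methoxybenzoate
Product: 16 {3-[(2E,4R)-4-{[tert-butyl(dimethyl)silyl]oxy}-3,7-dimethylocta-2,6-dien-1-yl]-4-methoxyphenyl}methanol
Conditions: i-Bu2AlH (2.5 equiv), CH2Cl2, −78 °C; aqueous potassium sodium tartrate
Reagents that add atoms: none
Why: Hydride reduction of the aryl ester to the benzylic alcohol with excess i-Bu2AlH, which leaves silyl ethers, aryl ethers and isolated alkenes alone.

Step 10
Reactants: 16 {3-[(2E,4R)-4-{[tert-butyl(dimethyl)silyl]oxy}-3,7-dimethylocta-2,6-dien-1-yl]-4-methoxyphenyl}methanol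
Product: 17 3-[(2E,4R)-4-{[tert-butyl(dimethyl)silyl]oxy}-3,7-dimethylocta-2,6-dien-1-yl]-4-methoxybenzaldehyde
Conditions: MnO2 (activated, excess), CH2Cl2, rt
Reagents that add atoms: none
Why: MnO2 oxidation of a benzylic alcohol stops at the aldehyde, and no other free hydroxyl is present.

Step 11
Reactants: 17 3-[(2E,4R)-4-{[tert-butyl(dimethyl)silyl]oxy}-3,7-dimethylocta-2,6-dien-1-yl]-4-methoxybenzaldehyde
Product: 18 ethyl (2Z)-3-{3-[(2E,4R)-4-{[tert-butyl(dimethyl)silyl]oxy}-3,7-dimethylocta-2,6-dien-1-yl]-4-methoxyphenyl}prop-2-enoate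
Conditions: ethyl 2-[bis(2-methylphenoxy)phosphoryl]acetate, NaH, THF, −78 to 0 °C
Reagents that add atoms: ethyl 2-[bis(2-methylphenoxy)phosphoryl]acetate, CCOC(=O)CP(=O)(Oc1ccccc1C)Oc1ccccc1C
Why: Ando variant of the Horner–Wadsworth–Emmons olefination, in which the electron-poor diaryl phosphonate makes elimination from the kinetically formed syn adduct fast and irreversible and should give the Z-cinnamate from the non-enolisable aryl aldehyde.

Step 12
Reactants: 18 ethyl (2Z)-3-{3-[(2E,4R)-4-{[tert-butyl(dimethyl)silyl]oxy}-3,7-dimethylocta-2,6-dien-1-yl]-4-methoxyphenyl}prop-2-enoate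
Product: 20 (2Z)-3-{3-[(2E,4R)-4-hydroxy-3,7-dimethylocta-2,6-dien-1-yl]-4-methoxyphenyl}prop-2-enoic acid, via hydroxy ethyl ester 19 (not isolated)
Conditions: Bu4NF, THF, rt; then LiOH, MeOH/H2O, rt; 1 M HCl to pH 3, 0 °C; light excluded
Reagents that add atoms: lithium hydroxide, [Li+].[OH-]
Why: Fluoride-mediated cleavage of the secondary TBS ether followed in the same flask by hydroxide saponification of the ethyl ester, neither of which should isomerise the Z-enoate or touch the stereocentre, with mild acidification freeing the hydroxy acid.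

Step 13
Reactants: 20 (2Z)-3-{3-[(2E,4R)-4-hydroxy-3,7-dimethylocta-2,6-dien-1-yl]-4-methoxyphenyl}prop-2-enoic acid
Product: 22 (2Z)-3-{3-[(2E,4R)-4-(acetyloxy)-3,7-dimethylocta-2,6-dien-1-yl]-4-methoxyphenyl}prop-2-enoic acid, via mixed acetic anhydride 21 (not isolated)
Conditions: Ac2O, pyridine, CH2Cl2, rt, dark; then H2O/THF, rt
Reagents that add atoms: acetic anhydride, CC(=O)OC(C)=O
Why: Pyridine-promoted O-acetylation of the secondary allylic alcohol with retention at C4′, the carboxyl group being acetylated in passing to a mixed anhydride that water cleaves at its acetyl carbonyl during work-up to return the free Z-acid.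

Compound list
1 | (tert-butyldimethylsilyloxy)acetaldehyde | CC(C)(C)[Si](C)(C)OCC=O | starting material
2 | 2-(triphenylphosphoranylidene)propanal | CC(C=O)=P(c1ccccc1)(c1ccccc1)c1ccccc1 | starting material
3 | (2E)-4-[(tert-butyldimethylsilyl)oxy]-2-methylbut-2-enal | CC(C)(C)[Si](C)(C)OC/C=C(\C)C=O | intermediate
4 | (4R,5E)-7-[(tert-butyldimethylsilyl)oxy]-5-methylhepta-1,5-dien-4-yl diisopinocampheylborinate (formed in the flask) | CC(C)(C)[Si](C)(C)OC/C=C(\C)[C@@H](CC=C)OB([C@H]1C[C@H]2C[C@@H]([C@@H]1C)C2(C)C)[C@H]1C[C@H]2C[C@@H]([C@@H]1C)C2(C)C | intermediate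
5 | (4R,5E)-7-[(tert-butyldimethylsilyl)oxy]-5-methylhepta-1,5-dien-4-ol | CC(C)(C)[Si](C)(C)OC/C=C(\C)[C@@H](CC=C)O | intermediate
6 | (4R,5E)-4,7-bis[(tert-butyldimethylsilyl)oxy]-5-methylhepta-1,5-diene | CC(C)(C)[Si](C)(C)OC/C=C(\C)[C@@H](CC=C)O[Si](C)(C)C(C)(C)C | intermediate
7 | (2E,4R)-1,4-bis[(tert-butyldimethylsilyl)oxy]-3,7-dimethylocta-2,6-diene | CC(C)(C)[Si](C)(C)OC/C=C(\C)[C@@H](CC=C(C)C)O[Si](C)(C)C(C)(C)C | intermediate
8 | (2E,4R)-4-[(tert-butyldimethylsilyl)oxy]-3,7-dimethylocta-2,6-dien-1-ol | OC/C=C(\C)[C@@H](CC=C(C)C)O[Si](C)(C)C(C)(C)C | intermediate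
9 | {[(2E,4R)-1-bromo-3,7-dimethylocta-2,6-dien-4-yl]oxy}(tert-butyl)dimethylsilane | BrC/C=C(\C)[C@@H](CC=C(C)C)O[Si](C)(C)C(C)(C)C | intermediate
10 | 2-chloro-1,1-dimethoxyethane | COC(CCl)OC | starting material
11 | lithium methoxyacetylide (formed in the flask) | [Li]C#COC | intermediate
12 | tert-butyl{[(4E,6R)-1-methoxy-5,9-dimethyldeca-4,8-dien-1-yn-6-yl]oxy}dimethylsilane | COC#CC/C=C(\C)[C@@H](CC=C(C)C)O[Si](C)(C)C(C)(C)C | intermediate
13 | methyl coumalate (methyl 2-oxo-2H-pyran-5-carboxylate) | COC(=O)C1=COC(=O)C=C1 | starting material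
14 | methyl 7-[(2E,4R)-4-{[tert-butyl(dimethyl)silyl]oxy}-3,7-dimethylocta-2,6-dien-1-yl]-8-methoxy-3-oxo-2-oxabicyclo[2.2.2]octa-5,7-diene-6-carboxylate (formed in the flask, bridgeheads unassigned) | COC(=O)C1=CC2C(=O)OC1C(C/C=C(\C)[C@@H](CC=C(C)C)O[Si](C)(C)C(C)(C)C)=C2OC | intermediate
15 | methyl 3-[(2E,4R)-4-{[tert-butyl(dimethyl)silyl]oxy}-3,7-dimethylocta-2,6-dien-1-yl]-4-methoxybenzoate | COC(=O)c1ccc(OC)c(C/C=C(\C)[C@@H](CC=C(C)C)O[Si](C)(C)C(C)(C)C)c1 | intermediate
16 | {3-[(2E,4R)-4-{[tert-butyl(dimethyl)silyl]oxy}-3,7-dimethylocta-2,6-dien-1-yl]-4-methoxyphenyl}methanol | OCc1ccc(OC)c(C/C=C(\C)[C@@H](CC=C(C)C)O[Si](C)(C)C(C)(C)C)c1 | intermediate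
17 | 3-[(2E,4R)-4-{[tert-butyl(dimethyl)silyl]oxy}-3,7-dimethylocta-2,6-dien-1-yl]-4-methoxybenzaldehyde | O=Cc1ccc(OC)c(C/C=C(\C)[C@@H](CC=C(C)C)O[Si](C)(C)C(C)(C)C)c1 | intermediate
18 | ethyl (2Z)-3-{3-[(2E,4R)-4-{[tert-butyl(dimethyl)silyl]oxy}-3,7-dimethylocta-2,6-dien-1-yl]-4-methoxyphenyl}prop-2-enoate | CCOC(=O)/C=C\c1ccc(OC)c(C/C=C(\C)[C@@H](CC=C(C)C)O[Si](C)(C)C(C)(C)C)c1 | intermediate
19 | ethyl (2Z)-3-{3-[(2E,4R)-4-hydroxy-3,7-dimethylocta-2,6-dien-1-yl]-4-methoxyphenyl}prop-2-enoate (formed in the flask) | CCOC(=O)/C=C\c1ccc(OC)c(C/C=C(\C)[C@@H](CC=C(C)C)O)c1 | intermediate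
20 | (2Z)-3-{3-[(2E,4R)-4-hydroxy-3,7-dimethylocta-2,6-dien-1-yl]-4-methoxyphenyl}prop-2-enoic acid | OC(=O)/C=C\c1ccc(OC)c(C/C=C(\C)[C@@H](CC=C(C)C)O)c1 | intermediate
21 | acetic (2Z)-3-{3-[(2E,4R)-4-(acetyloxy)-3,7-dimethylocta-2,6-dien-1-yl]-4-methoxyphenyl}prop-2-enoic anhydride (formed in the flask) | CC(=O)OC(=O)/C=C\c1ccc(OC)c(C/C=C(\C)[C@@H](CC=C(C)C)OC(C)=O)c1 | intermediate
22 | (2Z)-3-{3-[(2E,4R)-4-(acetyloxy)-3,7-dimethylocta-2,6-dien-1-yl]-4-methoxyphenyl}prop-2-enoic acid | COc1ccc(/C=C\C(=O)O)cc1C/C=C(\C)[C@@H](CC=C(C)C)OC(C)=O | target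

Total step count: 13.
Longest linear sequence: 13 steps (1 to 22); 10 and 13 each enter in a single step.

Steps most likely to fail

Step 8. The ynol ether may be lost to oligomerisation or adventitious hydration faster than it adds to the pyrone, or the polar, stepwise pathway may close in a [2+2] sense, so that little arene forms. The fallback gives up the ring construction and attaches the side chain to a preformed arene. It sets out from bromide 9. Commercial methyl 3-bromo-4-methoxybenzoate is borylated (B2pin2, Pd(dppf)Cl2, KOAc, dioxane, 80 °C) to methyl 4-methoxy-3-(4,4,5,5-tetramethyl-1,3,2-dioxaborolan-2-yl)benzoate F1. Suzuki–Miyaura allyl–aryl coupling of this boronate with 9 (Pd(PPh3)4, K2CO3, THF/H2O, 60 °C) should join the aryl group to the unhindered CH2 terminus of the allyl unit with the E-alkene intact. The fallback comes back to the route at 15.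

Step 7. The bromide may be consumed by N-alkylation with the liberated diethylamine, the skipped enyne may migrate into conjugation under the basic conditions, or substitution may occur with allylic transposition. The fallback replaces the basic SN2 alkylation by a neutral cross-coupling. It sets out from 9 and 10. The acetylide 11, generated as in step 7, is quenched with Bu3SnCl to give tributyl(methoxyethynyl)stannane F2, which is freed from amine by distillation. Stille coupling of this stannane with 9 (Pd(PPh3)4, THF, 50 °C) should form the same sp–sp3 bond at the primary allylic carbon. The fallback comes back to the route at 12.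

Step 11. The Z-selectivity of the olefination may erode with this electron-rich aldehyde, or the Z-ester may isomerise during isolation, giving an inseparable E/Z mixture. The fallback sets the cis geometry by syn-hydrogenation of an alkyne and sets out from aldehyde 17.
- Ohira–Bestmann homologation (dimethyl (1-diazo-2-oxopropyl)phosphonate, K2CO3, MeOH, rt) should give tert-butyl{[(2E,4R)-1-(5-ethynyl-2-methoxyphenyl)-3,7-dimethylocta-2,6-dien-4-yl]oxy}dimethylsilane F3.
- Deprotonation and carboxylation (n-BuLi, THF, −78 °C; ClCO2Et) should give ethyl 3-{3-[(2E,4R)-4-{[tert-butyl(dimethyl)silyl]oxy}-3,7-dimethylocta-2,6-dien-1-yl]-4-methoxyphenyl}prop-2-ynoate F4.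
- Semihydrogenation (H2, Pd on CaCO3 poisoned with Pb(OAc)2, quinoline, EtOAc) should deliver the Z-ester without reducing the trisubstituted alkenes.

The fallback comes back to the route at 18.

Further compounds
F1 | step 8 | methyl 4-methoxy-3-(4,4,5,5-tetramethyl-1,3,2-dioxaborolan-2-yl)benzoate | COC(=O)c1ccc(OC)c(c1)B1OC(C)(C)C(C)(C)O1
F2 | step 7 | tributyl(methoxyethynyl)stannane | CCCC[Sn](CCCC)(CCCC)C#COC
F3 | step 11 | tert-butyl{[(2E,4R)-1-(5-ethynyl-2-methoxyphenyl)-3,7-dimethylocta-2,6-dien-4-yl]oxy}dimethylsilane | C#Cc1ccc(OC)c(C/C=C(\C)[C@@H](CC=C(C)C)O[Si](C)(C)C(C)(C)C)c1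
F4 | step 11 | ethyl 3-{3-[(2E,4R)-4-{[tert-butyl(dimethyl)silyl]oxy}-3,7-dimethylocta-2,6-dien-1-yl]-4-methoxyphenyl}prop-2-ynoate | CCOC(=O)C#Cc1ccc(OC)c(C/C=C(\C)[C@@H](CC=C(C)C)O[Si](C)(C)C(C)(C)C)c1
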